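The constants used here are assumed; the result is computed.

We start from a ratio: the time a wholly free nucleophile would take to reach the wanted part, over the run time.

electrophile 28 mM; protonated nucleophile 25.2 mM; time 50 s

1. the concentration of free base at which the part of the electrophile that has reacted at 50 s is just 70%, in mM

- amounts and yields of acid set free count idle adduct too
- for a step with 2 of a species take k times the square, and two of it per event
- the amount of free base is what is sought; it is there from the start
- run time (flask): 50 s

Electrophile and nucleophile couple at 5.70 /M/s, and each coupling sets acid free. Without any acid on the nucleophile, the second-order law from these charges reaches 70% in 18.8 s. Over 50 s that gives 0.376. We call this the needed free share: the mean part of the unreacted nucleophile that must stand free of acid during the run.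

The base holds acid far more tightly than the nucleophile does, so we let the salt of the base fill first. We take the end share equal to the mean. That share stands at [acid set free] = 3.77 mM. At the wanted part the acid totals 44.8 mM, and 3.49 mM sits on nucleophile. We set aside the idle adduct, which binds acid more weakly than the protonated form does. The salt holds the rest, so we reckon 37.5 mM of free base.

One number is not enough. A falling share ends under its mean, which lowers the charge. Against that, dimerisation of the leftover base starts at a quarter of the coupling rate, which raises it. We commit to somewhat under 37.5 mM.

The forecast is 53 mM, above our figure. It reaches that from about 40 mM of base still surviving plus “roughly 12 to 13 mM lost early to fast dimerisation”.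

    acid set free + free base ⇌ salt of the base, settled at all times (K1 = 23000 /M)
    nucleophile + acid set free ⇌ idle adduct, settled at all times (K2 = 22 /M)
    2 free base → homo dimer (k3 = 3.34 /M/s)
    electrophile + nucleophile → acid set free + target (k4 = 5.70 /M/s)
    nucleophile + acid set free ⇌ protonated nucleophile, settled at all times (K5 = 440 /M)

The flask needs 32.9 mM, and with a fifth less of free base the part reacted is 65.0%. The same ratio, applied to readings from the flask charged with 32.9 mM, gives the mean free share so far. With 37.1% of the electrophile used at 5.00 s, it reads 0.848. Over the run the mean share is lower, at 0.376. With 79.5% used at 150 s, it reads 0.235.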